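**Strategy**

Everything rests on taking ring A apart into a vinylketene (C4a, C5, C6, C7) and an alkynyl ether (C8, C8a). The feature used is that ring A is a 1,3-dioxygenated benzene in which only C5 still carries hydrogen, and that the oxygen on C8a is at the same time the ring C heteroatom O1. An alkyne hung on the C2 oxygen is thus already tied to the ketene carbon C4a through C2–C3–C4. One irradiation of an (E)-dienyl α-diazoketone should then give Wolff shift, tethered [2+2] addition, 4π opening and 6π closure, building rings A and C together. The precursor bears a silyloxy group at C4 and the (S)-prenylethynyl ether at C2.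

Key step: step 12

**Remarks on the chemistry**

- Atom labels (O1, C2 … C8a, rings A and C) follow the flavanone numbering of the target.
- Assumption: the carbinol carbon that becomes C4 is carried as both epimers from step 10 to step 13, since it ends as the ketone; its SMILES are written without configuration.
- An ester cannot pass the KH and n-BuLi treatments that build the alkynyl ether, so the future C4 is held as a TIPS-protected primary alcohol through steps 3–5.
- The diazo group enters with the dienyl fragment and C4–C4a is made by a diazoketone aldol addition. This avoids diazo transfer next to a β-silyloxy group.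
- Structure check of the key step: 23 (C33H48N2O5Si) and 28 (C33H48O5Si) differ by N2 only, and C2 is (S) in 13, 23, 28 and 30. No change to connectivity or configuration was needed.
- The benzylic alkynyl ethers 11–13, 22 and 23 are kept at or below 25 °C, away from acid, and purified on Et3N-deactivated silica.
- Compounds 1, 5, 8, 14 and 15 are commercial.

**Route**

Step 1
Reactants: 1 ethyl 3-(3,4-dimethoxyphenyl)-3-oxopropanoate
Product: 2 ethyl (3S)-3-(3,4-dimethoxyphenyl)-3-hydroxypropanoate
Conditions: RuCl[(S,S)-TsDPEN](p-cymene) (1 mol %), HCO2H/Et3N (5:2), 30 °C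
Reagents that add atoms: none
Why: Noyori–Ikariya asymmetric transfer hydrogenation of an aryl ketone, in which hydride and proton pass through the six-membered bifunctional transition state with the aryl group held against the η6-arene, so the (S,S)-catalyst should deliver the (S)-carbinol (the future C2) as it does for acetophenones.

Step 2
Reactants: 2 ethyl (3S)-3-(3,4-dimethoxyphenyl)-3-hydroxypropanoate
Product: 3 (1S)-1-(3,4-dimethoxyphenyl)propane-1,3-diol
Conditions: LiAlH4, THF, 0 → 20 °C
Reagents that add atoms: none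
Why: Hydride reduction of the ester to the primary alcohol removes the ester before the strongly basic steps it could not survive and leaves the benzylic carbinol untouched.

Step 3
Reactants: 3 (1S)-1-(3,4-dimethoxyphenyl)propane-1,3-diol
Product: 4 (1S)-1-(3,4-dimethoxyphenyl)-3-(triisopropylsilyloxy)propan-1-ol
Conditions: i-Pr3SiCl (1.05 equiv), imidazole, CH2Cl2, 0 → 20 °C
Reagents that add atoms: chlorotriisopropylsilane, CC(C)[Si](Cl)(C(C)C)C(C)C
Why: Selective silylation of the primary hydroxyl over the hindered benzylic one by the bulky chlorosilane, the TIPS group being chosen because it resists 1,5 O→O migration under KH and survives n-BuLi.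

Step 4
Reactants: 4 (1S)-1-(3,4-dimethoxyphenyl)-3-(triisopropylsilyloxy)propan-1-ol; 5 trichloroethylene
Product: 7 [(3S)-3-{[(E)-1,2-dichloroethenyl]oxy}-3-(3,4-dimethoxyphenyl)propoxy]triisopropylsilane, via potassium alkoxide 6 (not isolated)
Conditions: KH (2 equiv), THF, 0 → 20 °C; then 5, –50 → 20 °C
Reagents that add atoms: none
Why: Greene dichlorovinyl ether synthesis, in which the potassium alkoxide adds anti to dichloroacetylene formed in the flask from trichloroethylene by dehydrochlorination, so the C–O bond at the stereocentre is never broken.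

Step 5
Reactants: 7 [(3S)-3-{[(E)-1,2-dichloroethenyl]oxy}-3-(3,4-dimethoxyphenyl)propoxy]triisopropylsilane; 8 prenyl bromide
Product: 11 [(3S)-3-(3,4-dimethoxyphenyl)-3-{(5-methylhex-4-en-1-yn-1-yl)oxy}propoxy]triisopropylsilane, via chloroethynyl ether 9 (not isolated), via lithium alkoxyacetylide 10 (not isolated)
Conditions: n-BuLi (2.2 equiv), THF, –78 → –40 °C; then 8, DMPU, –78 → 15 °C
Reagents that add atoms: none
Why: Greene alkynyl ether synthesis, in which dehydrochlorination to the chloroalkyne and Cl/Li exchange give the lithium alkoxyacetylide that is alkylated by SN2 at the primary carbon of the allylic bromide.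

Step 6
Reactants: 11 [(3S)-3-(3,4-dimethoxyphenyl)-3-{(5-methylhex-4-en-1-yn-1-yl)oxy}propoxy]triisopropylsilane
Product: 12 (3S)-3-(3,4-dimethoxyphenyl)-3-[(5-methylhex-4-en-1-yn-1-yl)oxy]propan-1-ol
Conditions: Bu4NF, THF, 0 → 20 °C; water
Reagents that add atoms: none
Why: Fluoride-induced cleavage of the silyl ether proceeds under basic conditions that the acid-labile alkynyl ether tolerates.

Step 7
Reactants: 12 (3S)-3-(3,4-dimethoxyphenyl)-3-[(5-methylhex-4-en-1-yn-1-yl)oxy]propan-1-ol
Product: 13 (3S)-3-(3,4-dimethoxyphenyl)-3-[(5-methylhex-4-en-1-yn-1-yl)oxy]propanal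
Conditions: Dess–Martin periodinane, pyridine, CH2Cl2, 0 °C
Reagents that add atoms: none
Why: Dess–Martin oxidation stops at the aldehyde under buffered, non-aqueous conditions that spare the alkynyl ether and the alkene, and the aldehyde is used at once.

Step 8
Reactants: 14 4-methylpent-3-en-1-ol; 15 1-(triphenylphosphoranylidene)propan-2-one
Product: 17 (3E)-7-methylocta-3,6-dien-2-one, via 4-methylpent-3-enal 16 (not isolated)
Conditions: Dess–Martin periodinane, pyridine, CH2Cl2, 0 → 20 °C; then 15, 20 °C
Reagents that add atoms: none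
Why: One-pot Dess–Martin oxidation and Wittig olefination, in which the isomerisation-prone β,γ-unsaturated aldehyde is trapped as it forms by the stabilised ylide, which should give the (E)-enone.

Step 9
Reactants: 17 (3E)-7-methylocta-3,6-dien-2-one
Product: 20 (3E)-1-diazo-7-methylocta-3,6-dien-2-one, via lithium dienolate 18 (not isolated), via trifluoroacetyl diketone 19 (not isolated)
Conditions: LiN(SiMe3)2, THF, –78 °C; CF3CO2CH2CF3, –78 °C; aq HCl; then MeSO2N3, Et3N, H2O, MeCN, 20 °C
Reagents that add atoms: methanesulfonyl azide, CS(=O)(=O)N=[N+]=[N-]; 2,2,2-trifluoroethyl trifluoroacetate, O=C(OCC(F)(F)F)C(F)(F)F (its acyl group is carried only by 19)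
Why: Danheiser detrifluoroacetylative diazo transfer, in which kinetic deprotonation at the methyl group and Claisen trifluoroacetylation activate the ketone for Regitz diazo transfer with loss of the trifluoroacetyl group, a sequence suited to enone-derived diazoketones that acyl chloride and diazomethane do not deliver cleanly.

Step 10
Reactants: 13 (3S)-3-(3,4-dimethoxyphenyl)-3-[(5-methylhex-4-en-1-yn-1-yl)oxy]propanal; 20 (3E)-1-diazo-7-methylocta-3,6-dien-2-one
Product: 22 (1S,6E)-4-diazo-1-(3,4-dimethoxyphenyl)-3-hydroxy-10-methyl-1-[(5-methylhex-4-en-1-yn-1-yl)oxy]undeca-6,9-dien-5-one (both C3 epimers), via lithiated diazoketone 21 (not isolated)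
Conditions: LiN(SiMe3)2, THF, –78 °C; then 13, –78 °C; pH 7 buffer
Reagents that add atoms: none
Why: Aldol-type addition of a lithiated α-diazoketone to an aldehyde forms C4–C4a with the diazo group already in place, and the new carbinol centre (the future C4) need not be controlled because it becomes the ketone.

Step 11
Reactants: 22 (1S,6E)-4-diazo-1-(3,4-dimethoxyphenyl)-3-hydroxy-10-methyl-1-[(5-methylhex-4-en-1-yn-1-yl)oxy]undeca-6,9-dien-5-one
Product: 23 (1S,6E)-3-(tert-butyldimethylsilyloxy)-4-diazo-1-(3,4-dimethoxyphenyl)-10-methyl-1-[(5-methylhex-4-en-1-yn-1-yl)oxy]undeca-6,9-dien-5-one (both C3 epimers)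
Conditions: t-BuMe2SiCl, imidazole, DMF, 0 → 20 °C
Reagents that add atoms: tert-butyldimethylsilyl chloride, CC(C)(C)[Si](C)(C)Cl
Why: Corey silylation of the secondary alcohol under non-acidic conditions free of Lewis acid that diazoketone and alkynyl ether tolerate, the silyl ether keeping the C4 oxygen from trapping the ketene in step 12.

Step 12
Reactants: 23 (1S,6E)-3-(tert-butyldimethylsilyloxy)-4-diazo-1-(3,4-dimethoxyphenyl)-10-methyl-1-[(5-methylhex-4-en-1-yn-1-yl)oxy]undeca-6,9-dien-5-one
Product: 28 (2S)-4-(tert-butyldimethylsilyloxy)-3',4'-dimethoxy-6,8-diprenylflavan-7-ol (both C4 epimers), via vinylketene 24 (not isolated), via bicyclic cyclobutenone 25 (not isolated), via dienylketene 26 (not isolated), via cyclohexadienone 27 (not isolated)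
Conditions: hν (Pyrex-filtered medium-pressure Hg lamp, λ > 300 nm), degassed PhMe (0.005 M), 15 °C; then 70 °C in the dark if 25 persists
Reagents that add atoms: none
Why: Proposed new method: irradiation expels N2 while the dienyl group shifts from C7 to C4a (photo-Wolff rearrangement) to give vinylketene 24, whose electrophilic carbonyl carbon C7 is attacked by the nucleophilic C8 of the alkynyl ether as C4a bonds to the oxygen-bearing C8a, so that a crossed [2+2] cycloaddition closes ring C as the six-membered half of fused cyclobutenone 25. Strain then drives conrotatory 4π opening to dienylketene 26 (the new C4a=C8a bond lies inside ring C, which places C5 and C8 cis as required), and 6π-electrocyclisation (C6–C7) followed by enolisation of dienone 27 closes ring A and leaves the ketene oxygen as the C7 phenol. The closest known chemistry is the intermolecular photochemical Danheiser benzannulation of α,β-unsaturated α′-diazoketones with alkoxyalkynes, together with intramolecular ketene [2+2] cycloadditions over short tethers; the untested part is the tethered union of ketene and alkynyl ether. No stereocentre is created, C2 is a spectator, and both C4 epimers converge on the same ketone later. The selectivity needed is the orientation of ketene and alkyne, which the four-atom O1–C2–C3–C4 tether and the polarisation of the alkynyl ether both dictate, together with Wolff shift in preference to 1,2-hydride shift from C4 (favoured by direct excitation of the acyclic diazoketone) and capture of the ketene by the alkynyl ether and not by a prenyl alkene (secured by the (E)-C5=C6 geometry and the far greater nucleophilicity of the alkynyl ether).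

Step 13
Reactants: 28 (2S)-4-(tert-butyldimethylsilyloxy)-3',4'-dimethoxy-6,8-diprenylflavan-7-ol
Product: 29 (2S)-3',4'-dimethoxy-6,8-diprenylflavan-4,7-diol (both C4 epimers)
Conditions: Bu4NF, THF, 0 °C; pH 7 buffer
Reagents that add atoms: none
Why: Fluoride cleavage of the benzylic silyl ether is placed before the oxidation so that the base-sensitive flavanone, whose ring opening at O1–C2 would racemise C2, never meets fluoride.

Step 14
Reactants: 29 (2S)-3',4'-dimethoxy-6,8-diprenylflavan-4,7-diol
Product: 30 (2S)-7-hydroxy-3',4'-dimethoxy-6,8-diprenylflavanone (IN0946)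
Conditions: activated MnO2, CH2Cl2, 20 °C, dark
Reagents that add atoms: none
Why: MnO2 oxidation is selective for the electron-rich benzylic carbinol under neutral conditions that leave C2, the phenol and the prenyl groups alone, and both C4 epimers give the same ketone.

**Compound list**

1 | ethyl 3-(3,4-dimethoxyphenyl)-3-oxopropanoate | CCOC(=O)CC(=O)c1ccc(OC)c(OC)c1 | starting material
2 | ethyl (3S)-3-(3,4-dimethoxyphenyl)-3-hydroxypropanoate | CCOC(=O)C[C@H](O)c1ccc(OC)c(OC)c1 | intermediate
3 | (1S)-1-(3,4-dimethoxyphenyl)propane-1,3-diol | OCC[C@H](O)c1ccc(OC)c(OC)c1 | intermediate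
4 | (1S)-1-(3,4-dimethoxyphenyl)-3-(triisopropylsilyloxy)propan-1-ol | CC(C)[Si](OCC[C@H](O)c1ccc(OC)c(OC)c1)(C(C)C)C(C)C | intermediate
5 | trichloroethylene | ClC=C(Cl)Cl | starting material
6 | potassium (1S)-1-(3,4-dimethoxyphenyl)-3-(triisopropylsilyloxy)propan-1-olate (formed in the flask) | CC(C)[Si](OCC[C@H]([O-])c1ccc(OC)c(OC)c1)(C(C)C)C(C)C.[K+] | intermediate
7 | [(3S)-3-{[(E)-1,2-dichloroethenyl]oxy}-3-(3,4-dimethoxyphenyl)propoxy]triisopropylsilane | CC(C)[Si](OCC[C@H](O/C(Cl)=C\Cl)c1ccc(OC)c(OC)c1)(C(C)C)C(C)C | intermediate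
8 | prenyl bromide (1-bromo-3-methylbut-2-ene) | CC(C)=CCBr | starting material
9 | [(3S)-3-(chloroethynyloxy)-3-(3,4-dimethoxyphenyl)propoxy]triisopropylsilane (formed in the flask) | CC(C)[Si](OCC[C@H](OC#CCl)c1ccc(OC)c(OC)c1)(C(C)C)C(C)C | intermediate
10 | lithium 2-{[(1S)-1-(3,4-dimethoxyphenyl)-3-(triisopropylsilyloxy)propyl]oxy}ethynide (formed in the flask) | CC(C)[Si](OCC[C@H](OC#C[Li])c1ccc(OC)c(OC)c1)(C(C)C)C(C)C | intermediate
11 | [(3S)-3-(3,4-dimethoxyphenyl)-3-{(5-methylhex-4-en-1-yn-1-yl)oxy}propoxy]triisopropylsilane | CC(C)[Si](OCC[C@H](OC#CCC=C(C)C)c1ccc(OC)c(OC)c1)(C(C)C)C(C)C | intermediate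
12 | (3S)-3-(3,4-dimethoxyphenyl)-3-[(5-methylhex-4-en-1-yn-1-yl)oxy]propan-1-ol | OCC[C@H](OC#CCC=C(C)C)c1ccc(OC)c(OC)c1 | intermediate
13 | (3S)-3-(3,4-dimethoxyphenyl)-3-[(5-methylhex-4-en-1-yn-1-yl)oxy]propanal | O=CC[C@H](OC#CCC=C(C)C)c1ccc(OC)c(OC)c1 | intermediate
14 | 4-methylpent-3-en-1-ol | CC(C)=CCCO | starting material
15 | 1-(triphenylphosphoranylidene)propan-2-one | CC(=O)C=P(c1ccccc1)(c1ccccc1)c1ccccc1 | starting material
16 | 4-methylpent-3-enal (formed in the flask) | CC(C)=CCC=O | intermediate
17 | (3E)-7-methylocta-3,6-dien-2-one | CC(=O)/C=C/CC=C(C)C | intermediate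
18 | lithium (3E)-7-methylocta-1,3,6-trien-2-olate (formed in the flask) | [Li+].[O-]C(=C)/C=C/CC=C(C)C | intermediate
19 | (5E)-1,1,1-trifluoro-9-methyldeca-5,8-diene-2,4-dione (not purified) | O=C(CC(=O)/C=C/CC=C(C)C)C(F)(F)F | intermediate
20 | (3E)-1-diazo-7-methylocta-3,6-dien-2-one | CC(C)=CC/C=C/C(=O)C=[N+]=[N-] | intermediate
21 | (3E)-1-diazo-1-lithio-7-methylocta-3,6-dien-2-one (formed in the flask) | CC(C)=CC/C=C/C(=O)C([Li])=[N+]=[N-] | intermediate
22 | (1S,6E)-4-diazo-1-(3,4-dimethoxyphenyl)-3-hydroxy-10-methyl-1-[(5-methylhex-4-en-1-yn-1-yl)oxy]undeca-6,9-dien-5-one, both C3 epimers (chain C3 is flavanone C4) | CC(C)=CC/C=C/C(=O)C(=[N+]=[N-])C(O)C[C@H](OC#CCC=C(C)C)c1ccc(OC)c(OC)c1 | intermediate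
23 | (1S,6E)-3-(tert-butyldimethylsilyloxy)-4-diazo-1-(3,4-dimethoxyphenyl)-10-methyl-1-[(5-methylhex-4-en-1-yn-1-yl)oxy]undeca-6,9-dien-5-one, both C3 epimers (key-step precursor) | CC(C)=CC/C=C/C(=O)C(=[N+]=[N-])C(O[Si](C)(C)C(C)(C)C)C[C@H](OC#CCC=C(C)C)c1ccc(OC)c(OC)c1 | intermediate
24 | (3E)-2-[(3S)-1-(tert-butyldimethylsilyloxy)-3-(3,4-dimethoxyphenyl)-3-{(5-methylhex-4-en-1-yn-1-yl)oxy}propyl]-7-methylocta-1,3,6-trien-1-one, the vinylketene (formed in the flask) | O=C=C(/C=C/CC=C(C)C)C(O[Si](C)(C)C(C)(C)C)C[C@H](OC#CCC=C(C)C)c1ccc(OC)c(OC)c1 | intermediate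
25 | (3S)-5-(tert-butyldimethylsilyloxy)-3-(3,4-dimethoxyphenyl)-8-(3-methylbut-2-enyl)-6-[(1E)-5-methylhexa-1,4-dienyl]-2-oxabicyclo[4.2.0]oct-1(8)-en-7-one (formed in the flask) | O=C1C(CC=C(C)C)=C2O[C@H](c3ccc(OC)c(OC)c3)CC(O[Si](C)(C)C(C)(C)C)C12/C=C/CC=C(C)C | intermediate
26 | 2-{(2S)-4-(tert-butyldimethylsilyloxy)-2-(3,4-dimethoxyphenyl)-5-[(1E)-5-methylhexa-1,4-dienyl]-3,4-dihydro-2H-pyran-6-yl}-5-methylhexa-1,4-dien-1-one, the dienylketene (formed in the flask) | O=C=C(CC=C(C)C)C1=C(/C=C/CC=C(C)C)C(O[Si](C)(C)C(C)(C)C)C[C@@H](c2ccc(OC)c(OC)c2)O1 | intermediate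
27 | (2S)-4-(tert-butyldimethylsilyloxy)-2-(3,4-dimethoxyphenyl)-6,8-bis(3-methylbut-2-enyl)-3,4-dihydro-2H-chromen-7(6H)-one, the keto tautomer of 28 (formed in the flask) | O=C1C(CC=C(C)C)C=C2C(O[Si](C)(C)C(C)(C)C)C[C@@H](c3ccc(OC)c(OC)c3)OC2=C1CC=C(C)C | intermediate
28 | (2S)-4-(tert-butyldimethylsilyloxy)-3',4'-dimethoxy-6,8-diprenylflavan-7-ol, both C4 epimers (key-step product) | COc1ccc([C@@H]2CC(O[Si](C)(C)C(C)(C)C)c3cc(CC=C(C)C)c(O)c(CC=C(C)C)c3O2)cc1OC | intermediate
29 | (2S)-3',4'-dimethoxy-6,8-diprenylflavan-4,7-diol, both C4 epimers | COc1ccc([C@@H]2CC(O)c3cc(CC=C(C)C)c(O)c(CC=C(C)C)c3O2)cc1OC | intermediate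
30 | (2S)-7-hydroxy-3',4'-dimethoxy-6,8-diprenylflavanone (IN0946) | COc1ccc([C@@H]2CC(=O)c3cc(CC=C(C)C)c(O)c(CC=C(C)C)c3O2)cc1OC | target

**Step count**

Total: 14 steps. Longest linear sequence: 12 steps (steps 1–7 and 10–14); steps 8 and 9 form the second branch.

**Steps most likely to fail**

1. Step 12. What may go wrong:
   - 1,2-hydride shift from C4 to the carbene carbon could outrun the Wolff shift.
   - The ketene may fail to reach the tethered alkyne in the crossed [2+2] geometry and dimerise instead.
   - The benzylic alkynyl ether may be lost by thermal sigmatropic rearrangement, or the diazo group may add to it as a dipole, before irradiation.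

   Fallback with known chemistry, setting out from 20 and 13 and coming back at 30. The intermolecular photochemical benzannulation of diazoketone 20 with alkynyl ether 13 (hν, λ > 300 nm, PhMe, 15 °C, irradiation continued until the cyclobutenone is consumed) should give (3S)-3-(3,4-dimethoxyphenyl)-3-[3-hydroxy-2,4-bis(3-methylbut-2-en-1-yl)phenoxy]propanal F1. In F1 the ketene oxygen is the free phenol between the two prenyl groups and the alkynyl ether oxygen carries the C2 side chain. Pinnick oxidation (NaClO2, NaH2PO4, excess 2-methylbut-2-ene, t-BuOH/H2O, 0 °C) should give (3S)-3-(3,4-dimethoxyphenyl)-3-[3-hydroxy-2,4-bis(3-methylbut-2-en-1-yl)phenoxy]propanoic acid F2. Intramolecular Friedel–Crafts acylation at C4a, the only free position ortho to the ether oxygen and para to the phenol ((CF3CO)2O, CH2Cl2, 0 °C, then aq NaHCO3), should close ring C to 30. This also makes steps 13 and 14 unnecessary.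

2. Step 10. What may go wrong:
   - Deprotonation at the doubly allylic position of the dienyl chain, with migration of the alkene into conjugation.
   - Enolisation of the aldehyde, or β-elimination of its alkynyloxy group.
   - Retro-aldol cleavage on work-up.

   Fallback, setting out from 17 and 13 and coming back at 23. Lithium enolate 18, made from 17 as in step 9, is added to 13 (THF, –78 °C) to give (1S,6E)-1-(3,4-dimethoxyphenyl)-3-hydroxy-10-methyl-1-[(5-methylhex-4-en-1-yn-1-yl)oxy]undeca-6,9-dien-5-one F3. Silylation (t-BuMe2SiCl, imidazole, DMF) gives its 3-(tert-butyldimethylsilyl) ether F4. Detrifluoroacetylative diazo transfer at the C4a methylene then gives 23. It runs with LiN(SiMe3)2 and CF3CO2CH2CF3 at –78 °C through the lithium enolate of F4 F5 and the 4-trifluoroacetyl derivative of F4 F6, followed by MeSO2N3, Et3N, MeCN. The order of C–C bond formation and diazo introduction is reversed.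

3. Step 5. What may go wrong:
   - Slow or SN2′ alkylation of the acetylide.
   - Base-induced migration of the skipped enyne to an allene.
   - Benzylic deprotonation by excess n-BuLi, with erosion at C2.
   - Thermal rearrangement of the benzylic alkynyl ether on warming.

   Fallback, setting out from 7 and coming back at 11. Acetylide 10 is generated as in step 5 and quenched with Bu3SnCl to give tributyl[2-{[(1S)-1-(3,4-dimethoxyphenyl)-3-(triisopropylsilyloxy)propyl]oxy}ethynyl]stannane F7. Stille coupling with 8 (Pd(PPh3)4, THF, 20 °C) should then attach the prenyl group at its primary carbon through the π-allyl complex to give 11. SN2 alkylation is replaced by cross-coupling.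

**Further compounds**

F1 | step 12 | (3S)-3-(3,4-dimethoxyphenyl)-3-[3-hydroxy-2,4-bis(3-methylbut-2-en-1-yl)phenoxy]propanal | CC(C)=CCc1ccc(O[C@@H](CC=O)c2ccc(OC)c(OC)c2)c(CC=C(C)C)c1O
F2 | step 12 | (3S)-3-(3,4-dimethoxyphenyl)-3-[3-hydroxy-2,4-bis(3-methylbut-2-en-1-yl)phenoxy]propanoic acid | CC(C)=CCc1ccc(O[C@@H](CC(=O)O)c2ccc(OC)c(OC)c2)c(CC=C(C)C)c1O
F3 | step 10 | (1S,6E)-1-(3,4-dimethoxyphenyl)-3-hydroxy-10-methyl-1-[(5-methylhex-4-en-1-yn-1-yl)oxy]undeca-6,9-dien-5-one (both C3 epimers) | CC(C)=CC/C=C/C(=O)CC(O)C[C@H](OC#CCC=C(C)C)c1ccc(OC)c(OC)c1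
F4 | step 10 | (1S,6E)-3-(tert-butyldimethylsilyloxy)-1-(3,4-dimethoxyphenyl)-10-methyl-1-[(5-methylhex-4-en-1-yn-1-yl)oxy]undeca-6,9-dien-5-one (both C3 epimers) | CC(C)=CC/C=C/C(=O)CC(O[Si](C)(C)C(C)(C)C)C[C@H](OC#CCC=C(C)C)c1ccc(OC)c(OC)c1
F5 | step 10 | lithium enolate of F4 (C4–C5 enolate, formed in the flask) | [Li+].[O-]C(=CC(O[Si](C)(C)C(C)(C)C)C[C@H](OC#CCC=C(C)C)c1ccc(OC)c(OC)c1)/C=C/CC=C(C)C
F6 | step 10 | 4-(trifluoroacetyl) derivative of F4 (not purified) | CC(C)=CC/C=C/C(=O)C(C(=O)C(F)(F)F)C(O[Si](C)(C)C(C)(C)C)C[C@H](OC#CCC=C(C)C)c1ccc(OC)c(OC)c1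
F7 | step 5 | tributyl[2-{[(1S)-1-(3,4-dimethoxyphenyl)-3-(triisopropylsilyloxy)propyl]oxy}ethynyl]stannane | CC(C)[Si](OCC[C@H](OC#C[Sn](CCCC)(CCCC)CCCC)c1ccc(OC)c(OC)c1)(C(C)C)C(C)C
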